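**Retrosynthetic overview**

1. Target 18 ⇐ epoxygermacrene (Z)-cinnamate 16 by a transannular epoxide–olefin cyclisation ended by a Grob-type 1,3-fragmentation: C1–C5 and C5–C10 form and C4–C5 breaks, so the cyclohexane and the cyclopropane appear together and C4 becomes the methyl ketone.
2. 16 ⇐ syn-6,8-diol 12 (O8 acylation with phenylpropiolic acid, then Lindlar) ⇐ β-hydroxy ketone 10 (chelation-controlled reduction).
3. 10 ⇐ acyclic keto aldehyde 7 by closing the ten-membered ring at C6–C7, the bond closed in germacrene biosynthesis, through conjugate methylation and zinc-enolate aldol addition; this also builds the isopropyl group.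
4. 7 ⇐ geraniol (C10; the Sharpless oxirane is the only external source of chirality) + CO + propenylstannane 6 (C4) + Me2Zn (C1).
5. Ring order: ten-membered carbocycle (step 5), then the six- and three-membered rings in one operation (step 9).

Assumption: atoms are numbered as in germacrane/guaiane (ring C1–C10, C14 on C10, C15 on C4, isopropyl C11–C13 on C7); changes of R/S letters at C6, C7 and the oxirane CH along the route are CIP priority effects only, except at C5 in step 9; stannane 6 is drawn as the E isomer, its geometry being lost in step 5.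

**Route**

Step 1
Reactants: 1 geraniol
Product: 2 [(2S,3S)-3-methyl-3-(4-methylpent-3-en-1-yl)oxiran-2-yl]methanol
Conditions: Ti(OiPr)4 (5 mol %), L-(+)-diethyl tartrate (7 mol %), tBuOOH (2 equiv), 4 Å MS, CH2Cl2, −20 °C
Reagents that add atoms: tert-butyl hydroperoxide, CC(C)(C)OO
Why: Sharpless asymmetric epoxidation of the allylic alcohol: the L-(+)-tartrate titanium complex delivers oxygen to one face of the 2,3-alkene and sets both oxirane centres (later C4 and C5) as 2S,3S in about 95% ee, leaving the remote trisubstituted alkene untouched.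

Step 2
Reactants: 2 [(2S,3S)-3-methyl-3-(4-methylpent-3-en-1-yl)oxiran-2-yl]methanol
Product: 3 (2E)-5-[(2S,3S)-3-(hydroxymethyl)-2-methyloxiran-2-yl]-2-methylpent-2-en-1-ol
Conditions: SeO2 (0.3 equiv), tBuOOH (3 equiv), salicylic acid (0.1 equiv), CH2Cl2, 0 °C → rt
Reagents that add atoms: tert-butyl hydroperoxide, CC(C)(C)OO (oxygen relayed by the SeO2 catalyst)
Why: Selenium dioxide allylic oxidation (ene reaction, then [2,3]-sigmatropic shift) hydroxylates only the E-methyl group of the trisubstituted alkene with retention of E geometry; no stereocentre is formed.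

Step 3
Reactants: 3 (2E)-5-[(2S,3S)-3-(hydroxymethyl)-2-methyloxiran-2-yl]-2-methylpent-2-en-1-ol
Product: 5 (2R,3S)-3-[(3E)-5-chloro-4-methylpent-3-en-1-yl]-3-methyloxirane-2-carbaldehyde, via chloro alkoxysulfonium chloride 4 (not isolated)
Conditions: NCS (2.3 equiv), Me2S (2.6 equiv), CH2Cl2, −25 → 0 °C, 1 h; then −40 °C, Et3N (3 equiv)
Reagents that add atoms: N-chlorosuccinimide, O=C1CCC(=O)N1Cl
Why: Corey–Kim chemistry used twice in one flask: both hydroxyls form alkoxysulfonium salts, the allylic one is displaced by chloride at 0 °C to the primary allylic chloride with the E alkene intact, and the non-allylic one (4) waits until triethylamine converts it into the aldehyde (Corey–Kim oxidation); the oxirane centres are untouched.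

Step 4
Reactants: 5 (2R,3S)-3-[(3E)-5-chloro-4-methylpent-3-en-1-yl]-3-methyloxirane-2-carbaldehyde; 6 tributyl[(1E)-prop-1-en-1-yl]stannane
Product: 7 (2R,3S)-3-methyl-3-[(3E,7E)-4-methyl-6-oxonona-3,7-dien-1-yl]oxirane-2-carbaldehyde
Conditions: Pd2(dba)3 (2.5 mol %), PPh3 (10 mol %), CO (3 atm), THF, 50 °C
Reagents that add atoms: carbon monoxide, [C-]#[O+]
Why: Carbonylative Stille coupling: zerovalent palladium ionises the allylic chloride, CO inserts at the unsubstituted allyl terminus and the propenyl group is transferred from tin, giving the allyl vinyl ketone with the E trisubstituted alkene retained and the aldehyde and oxirane untouched; no stereocentre is formed.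

Step 5
Reactants: 7 (2R,3S)-3-methyl-3-[(3E,7E)-4-methyl-6-oxonona-3,7-dien-1-yl]oxirane-2-carbaldehyde
Product: 10 (1(10)E,4S,5S,6R,7S)-4,5-epoxy-6-hydroxygermacr-1(10)-en-8-one, via methylzinc (Z)-enolate 8 (not isolated), via methylzinc aldolate 9 (not isolated)
Conditions: Me2Zn (3 equiv), Cu(OTf)2 (5 mol %), P(OEt)3 (10 mol %), toluene, −20 → 0 °C, syringe-pump addition of 7 over 8 h (final 2 mM); aq NH4Cl
Reagents that add atoms: dimethylzinc, C[Zn]C
Why: Proposed new method: copper-catalysed 1,4-addition of Me2Zn to the crotonyl enone builds the isopropyl group and gives the C7 zinc enolate 8 regiospecifically (base enolisation would instead occur at the doubly activated C9), and this enolate adds to the non-enolisable epoxy aldehyde through a zinc-bridged six-membered transition state to close the ten-membered ring at C6–C7; because the E alkene and the trans-oxirane let the ring close only with a gauche C5–C6–C7–C8 torsion, C5 sits pseudo-axial and the Z enolate gives the 6,7-anti aldol (6R,7S), while zinc chelation by the oxirane oxygen (Cram-chelate) sets the threo C5/C6 relationship; closest known reactions are tandem copper-catalysed conjugate addition/aldol cyclisations of dialkylzincs and zinc- or chromium-mediated carbonyl-allylation closures of 2,3-epoxyfarnesal-type chains to ten-membered rings.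

Step 6
Reactants: 10 (1(10)E,4S,5S,6R,7S)-4,5-epoxy-6-hydroxygermacr-1(10)-en-8-one
Product: 12 (1(10)E,4S,5S,6R,7R,8R)-4,5-epoxygermacr-1(10)-ene-6,8-diol, via diethylboryl chelate 11 (not isolated)
Conditions: Et2BOMe (1.1 equiv), THF/MeOH (4:1), −78 °C; NaBH4 (1.2 equiv); then MeOH, evaporation (3×)
Reagents that add atoms: none
Why: Narasaka–Prasad reduction: the six-membered boron chelate 11 of the β-hydroxy ketone is attacked axially by external hydride, giving the 6,8-syn diol (8R) without touching the oxirane or the alkene.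

Step 7
Reactants: 12 (1(10)E,4S,5S,6R,7R,8R)-4,5-epoxygermacr-1(10)-ene-6,8-diol; 13 3-phenylprop-2-ynoic acid
Product: 15 (1(10)E,4S,5S,6R,7S,8R)-4,5-epoxy-6-hydroxygermacr-1(10)-en-8-yl 3-phenylprop-2-ynoate, via O-acylisourea 14 (not isolated)
Conditions: DIC (1.1 equiv), DMAP (0.1 equiv), CH2Cl2, −20 → 0 °C
Reagents that add atoms: none
Why: Steglich esterification: the C6 hydroxyl (next to the fully substituted oxirane carbon and hydrogen-bonded to the oxirane oxygen) should react more slowly than the C8 hydroxyl flanked by CH2, so one equivalent of activated acid acylates O8 only; no stereocentre is touched.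

Step 8
Reactants: 15 (1(10)E,4S,5S,6R,7S,8R)-4,5-epoxy-6-hydroxygermacr-1(10)-en-8-yl 3-phenylprop-2-ynoate
Product: 16 (1(10)E,4S,5S,6R,7S,8R)-4,5-epoxy-6-hydroxygermacr-1(10)-en-8-yl (2Z)-3-phenylprop-2-enoate
Conditions: H2 (1 atm), Pd/CaCO3 poisoned with Pb(OAc)2, quinoline, EtOAc, rt, dark
Reagents that add atoms: none
Why: Lindlar semihydrogenation: syn delivery of H2 to the alkyne on the poisoned palladium surface gives the Z cinnamate, and the trisubstituted ring alkene and the oxirane are not reduced.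

Step 9
Reactants: 16 (1(10)E,4S,5S,6R,7S,8R)-4,5-epoxy-6-hydroxygermacr-1(10)-en-8-yl (2Z)-3-phenylprop-2-enoate
Product: 18 (1S,3R,4S,5S,6R,7R)-5-hydroxy-1-methyl-7-(3-oxobutyl)-4-(propan-2-yl)bicyclo[4.1.0]heptan-3-yl (2Z)-3-phenylprop-2-enoate, via 4-hydroxyguaian-10-yl cation 17 (not isolated)
Conditions: (CF3)2CHOH (HFIP), 5 mM, 0 °C → rt, dark
Reagents that add atoms: none
Why: Proposed new method: hydrogen bonding from HFIP activates the oxirane, the C1=C10 π bond held across the ring attacks C5 with inversion (C1–C5 bond, tertiary cation 17 at C10), and the C4–C5 σ bond lying anti to the empty orbital then closes C5–C10 while C4 leaves as the methyl ketone (Grob-type 1,3-fragmentation), faster than trapping in the non-nucleophilic medium; both new bonds form on one face of the E alkene, so C2 and C14 stay cis on the cyclopropane (1R,10S in germacrane numbering, side chain exo), the double inversion at C5 gives 5R, and C6, C7 and C8 are carried over unchanged; closest known reaction type is the acid- or heat-induced transannular cyclisation of germacrene 4,5-epoxides to guaianes and of germacrone 4,5-epoxide to the seco-guaiane curcumenone.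

**Compound list**

1 | geraniol, (2E)-3,7-dimethylocta-2,6-dien-1-ol | CC(C)=CCC/C(C)=C/CO | starting material
2 | [(2S,3S)-3-methyl-3-(4-methylpent-3-en-1-yl)oxiran-2-yl]methanol | CC(C)=CCC[C@]1(C)O[C@H]1CO | intermediate
3 | (2E)-5-[(2S,3S)-3-(hydroxymethyl)-2-methyloxiran-2-yl]-2-methylpent-2-en-1-ol | OC/C(C)=C/CC[C@]1(C)O[C@H]1CO | intermediate
4 | {[(2S,3S)-3-[(3E)-5-chloro-4-methylpent-3-en-1-yl]-3-methyloxiran-2-yl]methoxy}dimethylsulfonium chloride (formed in the flask) | ClC/C(C)=C/CC[C@]1(C)O[C@H]1CO[S+](C)C.[Cl-] | intermediate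
5 | (2R,3S)-3-[(3E)-5-chloro-4-methylpent-3-en-1-yl]-3-methyloxirane-2-carbaldehyde | ClC/C(C)=C/CC[C@]1(C)O[C@H]1C=O | intermediate
6 | tributyl[(1E)-prop-1-en-1-yl]stannane | C/C=C/[Sn](CCCC)(CCCC)CCCC | starting material
7 | (2R,3S)-3-methyl-3-[(3E,7E)-4-methyl-6-oxonona-3,7-dien-1-yl]oxirane-2-carbaldehyde | C/C=C/C(=O)C/C(C)=C/CC[C@]1(C)O[C@H]1C=O | intermediate
8 | methylzinc (Z)-enolate (O8–ZnMe, C7=C8) of the 1,4-methyl adduct of 7, isopropyl on C7 cis to oxygen (formed in the flask) | CC(C)/C=C(\O[Zn]C)C/C(C)=C/CC[C@]1(C)O[C@H]1C=O | intermediate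
9 | methylzinc aldolate, the O6–ZnMe alkoxide of 10 (formed in the flask) | C/C1=C\CC[C@]2(C)O[C@H]2[C@H](O[Zn]C)[C@H](C(C)C)C(=O)C1 | intermediate
10 | (1(10)E,4S,5S,6R,7S)-4,5-epoxy-6-hydroxygermacr-1(10)-en-8-one | C/C1=C\CC[C@]2(C)O[C@H]2[C@H](O)[C@H](C(C)C)C(=O)C1 | intermediate
11 | O6-diethylboryl derivative of 10, boron chelated by the C8 carbonyl (formed in the flask) | C/C1=C\CC[C@]2(C)O[C@H]2[C@H](OB(CC)CC)[C@H](C(C)C)C(=O)C1 | intermediate
12 | (1(10)E,4S,5S,6R,7R,8R)-4,5-epoxygermacr-1(10)-ene-6,8-diol | C/C1=C\CC[C@]2(C)O[C@H]2[C@H](O)[C@H](C(C)C)[C@H](O)C1 | intermediate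
13 | 3-phenylprop-2-ynoic acid (phenylpropiolic acid) | OC(=O)C#Cc1ccccc1 | starting material
14 | O-(3-phenylprop-2-ynoyl)-N,N'-diisopropylisourea (formed in the flask) | CC(C)N=C(NC(C)C)OC(=O)C#Cc1ccccc1 | intermediate
15 | (1(10)E,4S,5S,6R,7S,8R)-4,5-epoxy-6-hydroxygermacr-1(10)-en-8-yl 3-phenylprop-2-ynoate | C/C1=C\CC[C@]2(C)O[C@H]2[C@H](O)[C@H](C(C)C)[C@H](OC(=O)C#Cc3ccccc3)C1 | intermediate
16 | (1(10)E,4S,5S,6R,7S,8R)-4,5-epoxy-6-hydroxygermacr-1(10)-en-8-yl (2Z)-3-phenylprop-2-enoate | C/C1=C\CC[C@]2(C)O[C@H]2[C@H](O)[C@H](C(C)C)[C@H](OC(=O)/C=C\c3ccccc3)C1 | intermediate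
17 | 4,6-dihydroxy-8-[(Z)-cinnamoyloxy]guaian-10-yl cation with new C1–C5 bond and H1 anti to H5 (formed in the flask) | C[C+]1C[C@@H](OC(=O)/C=C\c2ccccc2)[C@@H](C(C)C)[C@@H](O)[C@H]3[C@H]1CC[C@]3(C)O | intermediate
18 | (1S,3R,4S,5S,6R,7R)-5-hydroxy-1-methyl-7-(3-oxobutyl)-4-(propan-2-yl)bicyclo[4.1.0]heptan-3-yl (2Z)-3-phenylprop-2-enoate (CNP0217452.3) | CC(=O)CC[C@@H]1[C@H]2[C@H](O)[C@H](C(C)C)[C@H](OC(=O)/C=C\c3ccccc3)C[C@]21C | target

**Step count and risks**

Total step count: 9. Longest linear sequence: 9 steps (geraniol 1 to 18); 6 and 13 are bought.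

The three steps most likely to fail:

Step 5 (ten-membered ring closure). The risks are oligomerisation, slow methyl transfer at high dilution, and above all an unproven diastereoselectivity at C6/C7. The fallback closes the same bond by a samarium Reformatsky reaction, in which the enolate is made from a halide under conditions known to favour medium rings. It sets out from diol 3. Corey–Kim chlorination without the amine stage and with aqueous work-up gives [(2S,3S)-3-[(3E)-5-chloro-4-methylpent-3-en-1-yl]-3-methyloxiran-2-yl]methanol F1. Carbonylative Stille coupling with 6 gives (2E,6E)-9-[(2S,3S)-3-(hydroxymethyl)-2-methyloxiran-2-yl]-6-methylnona-2,6-dien-4-one F2. Copper-catalysed Me2Zn addition with NBS quench of the zinc enolate gives (6E)-3-bromo-9-[(2S,3S)-3-(hydroxymethyl)-2-methyloxiran-2-yl]-2,6-dimethylnon-6-en-4-one F3 as both C3 epimers. Dess–Martin oxidation gives (2R,3S)-3-[(3E)-7-bromo-4,8-dimethyl-6-oxonon-3-en-1-yl]-3-methyloxirane-2-carbaldehyde F4. SmI2 (THF, −78 °C, 2 mM) then forms the samarium enolate at C7 only and closes it onto the aldehyde through a samarium chelate, returning to the route at hydroxy ketone 10.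

Step 7 (O8 versus O6 acylation). If the two secondary hydroxyls are not differentiated, O6 is masked before O8 exists. The fallback sets out from 10. Neutral p-methoxybenzylation (2-(4-methoxybenzyloxy)-4-methylquinoline, MeOTf, MgO, PhCF3) gives (1(10)E,4S,5S,6R,7S)-4,5-epoxy-6-[(4-methoxybenzyl)oxy]germacr-1(10)-en-8-one F5. Chelation-controlled reduction with Zn(BH4)2 (Et2O, −30 °C) gives the syn alcohol (1(10)E,4S,5S,6R,7R,8R)-4,5-epoxy-6-[(4-methoxybenzyl)oxy]germacr-1(10)-en-8-ol F6. Esterification with 13 (DIC, DMAP) gives (1(10)E,4S,5S,6R,7R,8R)-4,5-epoxy-6-[(4-methoxybenzyl)oxy]germacr-1(10)-en-8-yl 3-phenylprop-2-ynoate F7. DDQ in CH2Cl2/pH 7 buffer removes the benzyl ether and rejoins the route at 15.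

Step 9 (cyclisation/fragmentation cascade). The cation 17 may instead lose a proton to give guaiane alkenes or be trapped by O6; the oxirane may rearrange to a ketone; or the ring may cyclise through the conformer that leads to cis-fused guaianes. The fallback masks O6 and replaces solvent activation by a stoichiometric aluminium Lewis acid, so that O4 becomes an aluminium alkoxide that drives the fragmentation. It sets out from 16. Silylation (TESCl, imidazole, DMAP, DMF) gives (1(10)E,4S,5S,6R,7R,8R)-4,5-epoxy-6-[(triethylsilyl)oxy]germacr-1(10)-en-8-yl (2Z)-3-phenylprop-2-enoate F8. Et2AlCl (1.5 equiv, CH2Cl2, −78 °C) gives the triethylsilyl ether of 18 at its free hydroxyl F9. HF·pyridine in THF removes the silyl group and rejoins the route at 18.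

**Further compounds**

F1 | step 5 | [(2S,3S)-3-[(3E)-5-chloro-4-methylpent-3-en-1-yl]-3-methyloxiran-2-yl]methanol | ClC/C(C)=C/CC[C@]1(C)O[C@H]1CO
F2 | step 5 | (2E,6E)-9-[(2S,3S)-3-(hydroxymethyl)-2-methyloxiran-2-yl]-6-methylnona-2,6-dien-4-one | C/C=C/C(=O)C/C(C)=C/CC[C@]1(C)O[C@H]1CO
F3 | step 5 | (6E)-3-bromo-9-[(2S,3S)-3-(hydroxymethyl)-2-methyloxiran-2-yl]-2,6-dimethylnon-6-en-4-one, both C3 epimers | CC(C)C(Br)C(=O)C/C(C)=C/CC[C@]1(C)O[C@H]1CO
F4 | step 5 | (2R,3S)-3-[(3E)-7-bromo-4,8-dimethyl-6-oxonon-3-en-1-yl]-3-methyloxirane-2-carbaldehyde, both epimers at the bromine-bearing carbon | CC(C)C(Br)C(=O)C/C(C)=C/CC[C@]1(C)O[C@H]1C=O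
F5 | step 7 | (1(10)E,4S,5S,6R,7S)-4,5-epoxy-6-[(4-methoxybenzyl)oxy]germacr-1(10)-en-8-one | C/C1=C\CC[C@]2(C)O[C@H]2[C@H](OCc3ccc(OC)cc3)[C@H](C(C)C)C(=O)C1
F6 | step 7 | (1(10)E,4S,5S,6R,7R,8R)-4,5-epoxy-6-[(4-methoxybenzyl)oxy]germacr-1(10)-en-8-ol | C/C1=C\CC[C@]2(C)O[C@H]2[C@H](OCc3ccc(OC)cc3)[C@H](C(C)C)[C@H](O)C1
F7 | step 7 | (1(10)E,4S,5S,6R,7R,8R)-4,5-epoxy-6-[(4-methoxybenzyl)oxy]germacr-1(10)-en-8-yl 3-phenylprop-2-ynoate | C/C1=C\CC[C@]2(C)O[C@H]2[C@H](OCc3ccc(OC)cc3)[C@H](C(C)C)[C@H](OC(=O)C#Cc4ccccc4)C1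
F8 | step 9 | (1(10)E,4S,5S,6R,7R,8R)-4,5-epoxy-6-[(triethylsilyl)oxy]germacr-1(10)-en-8-yl (2Z)-3-phenylprop-2-enoate | C/C1=C\CC[C@]2(C)O[C@H]2[C@H](O[Si](CC)(CC)CC)[C@H](C(C)C)[C@H](OC(=O)/C=C\c3ccccc3)C1
F9 | step 9 | triethylsilyl ether of 18 at its free hydroxyl | CC(=O)CC[C@@H]1[C@H]2[C@H](O[Si](CC)(CC)CC)[C@H](C(C)C)[C@H](OC(=O)/C=C\c3ccccc3)C[C@]21C
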